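Bonds cut, in retrosynthetic order: the aryl ketone is traced back to a β-aryl acrylate (its C=C is cleaved last) and the C3 hydroxymethyl to a formyl group; the oxolane C2–C3 bond is then cut and C2 rejoined to the formyl oxygen, which opens the ring to a seven-membered 2-aryl-4,5-dihydro-1,3-dioxepine; the C4–alkenyl bond and the two acetal C–O bonds follow.
Enabling feature: oxolane C2 is a benzylic carbon on the ring oxygen and sits β to the formyl carbon (a cyclic aldol retron); C5, C4, C3 and the hydroxymethyl carbon form a 1,4-dioxygenated C4 unit that maps onto but-2-ene-1,4-diol, and C2 is the carbonyl carbon of 3,4,5-trimethoxybenzaldehyde.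
Forward order: acetalisation closes the dioxepine ring; an enantioselective Heck alkenylation joins the masked aroyl unit at C5 and leaves a vinyl acetal; a Lewis acid 1,3 O-to-C shift contracts the seven-membered ring to the oxolane (no other ring is made); borohydride, dihydroxylation and glycol cleavage finish.
Stereochemistry: target C4 comes from the palladium/tBu-PHOX catalyst (5R in the dioxepine); C3 (trans to C4) and C2 (cis to C3) are relayed from it in the kinetically controlled contraction and frozen by immediate reduction; C4 ends α to the ketone in its preferred trans relation to C3.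

Key step: step 4

Assumption: (S)-tBu-PHOX is taken to give the 5R Heck product by analogy with related cyclic alkenes; should the sense be opposite, the (R)-ligand is used and nothing else changes.
Locants used below: oxolane O1, C2 (aryl), C3 (CH2OH), C4 (aroyl), C5; dioxepine O1, C2 (acetal), O3, C4, C5, C6, C7.

Step 1
Reactants: 1 (Z)-but-2-ene-1,4-diol; 2 3,4,5-trimethoxybenzaldehyde
Product: 3 2-(3,4,5-trimethoxyphenyl)-4,7-dihydro-1,3-dioxepine
Conditions: p-TsOH·H2O (cat.), benzene, reflux, Dean–Stark
Reagents that add atoms: none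
Why: Acid-catalysed acetalisation driven by azeotropic removal of water closes the seven-membered ring because the Z alkene holds both hydroxyls within reach of one carbonyl carbon; no stereocentre arises, since the acetal carbon lies on the mirror plane of the ring.

Step 2
Reactants: 4 ethyl 3-oxo-3-(3,4,5-trimethoxyphenyl)propanoate
Product: 5 ethyl (2Z)-3-(3,4,5-trimethoxyphenyl)-3-{[(trifluoromethyl)sulfonyl]oxy}prop-2-enoate
Conditions: (CF3SO2)2O, aq. LiOH, toluene, 5 °C
Reagents that add atoms: trifluoromethanesulfonic anhydride, O=S(=O)(OS(=O)(=O)C(F)(F)F)C(F)(F)F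
Why: O-Triflation of a β-keto ester enolate: LiOH gives the lithium-chelated Z enolate, which the anhydride traps on oxygen to give the Z enol triflate; the geometry only has to be uniform, because this alkene is cleaved in step 6.

Step 3
Reactants: 3 2-(3,4,5-trimethoxyphenyl)-4,7-dihydro-1,3-dioxepine; 5 ethyl (2Z)-3-(3,4,5-trimethoxyphenyl)-3-{[(trifluoromethyl)sulfonyl]oxy}prop-2-enoate
Product: 6 ethyl (2E)-3-[(5R)-2-(3,4,5-trimethoxyphenyl)-4,5-dihydro-1,3-dioxepin-5-yl]-3-(3,4,5-trimethoxyphenyl)prop-2-enoate (both epimers at the acetal carbon C2)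
Conditions: Pd2(dba)3 (3 mol%), (S)-tBu-PHOX (7 mol%), iPr2NEt, THF, 60 °C
Reagents that add atoms: none
Why: Enantioselective intermolecular Heck alkenylation by the cationic pathway: the alkenyl triflate adds to zerovalent palladium with retention of geometry, the P,N ligand steers syn-carbopalladation to one of the two enantiotopic alkene carbons and so sets C5 (R), and syn β-hydride elimination can only go toward C7 (the C5 hydrogen is anti to palladium), which leaves the C6=C7 enol ether; the acetal carbon becomes a second stereocentre of no consequence, and alkenyl triflates with a cis ester group are established partners for this reaction on cyclic alkenes.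

Step 4
Reactants: 6 ethyl (2E)-3-[(5R)-2-(3,4,5-trimethoxyphenyl)-4,5-dihydro-1,3-dioxepin-5-yl]-3-(3,4,5-trimethoxyphenyl)prop-2-enoate
Product: 8 ethyl (2E)-3-[(3R,4R,5R)-4-(hydroxymethyl)-5-(3,4,5-trimethoxyphenyl)oxolan-3-yl]-3-(3,4,5-trimethoxyphenyl)prop-2-enoate, via oxolane-3-carbaldehyde 7 (not isolated)
Conditions: Me3SiOSO2CF3 (20 mol%), CH2Cl2, −78 °C; then NaBH4, MeOH, −78 to −40 °C
Reagents that add atoms: none
Why: The silyl triflate silylates the enol-ether oxygen O1 and the C2–O1 bond ionises to an aryl-stabilised E oxocarbenium ion (C2=O3) that stays tethered through C4 and C5 to a Z silyl enol ether (O1–C7=C6); C6 then adds to C2 in an intramolecular Mukaiyama-aldol-type step and the silyl group is released as the C7 formyl group forms, so the acid turns over. The closest known reaction is this same Lewis acid 1,3 oxygen-to-carbon ring contraction (Petasis–Ferrier-type vinyl acetal rearrangement) of 4,5-dihydro-1,3-dioxepines to oxolane-3-carbaldehydes, the ester-bearing alkenyl group at C5 being only a new substituent. One ring is closed, the oxolane (O3, C2, C6, C5, C4), in a 5-(enolexo)-endo-trig mode (the C=O+ bond inside the new ring, the enol C=C outside), which is usual for tethered oxocarbenium ions. The new centre at old C6 (oxolane C3) is controlled by the catalyst-set C5: with the C5 alkenyl group pseudoequatorial in the chair-like ring, C2 moves across the face of the enol ether on which it already lies, which puts the formyl carbon trans to the C5 substituent; the new centre at C2 is controlled kinetically, the compact E-oxocarbenium/Z-enol ion pair collapsing at −78 °C with aryl cis to formyl, and both acetal epimers of 6 should converge because C2 is planar in the cation. The step needs 2,3-cis/3,4-trans diastereoselectivity and cleavage of C2–O1 rather than C2–O3: the enol oxygen is by far the better leaving group, the ester-deactivated trisubstituted alkene is too electron-poor to intercept the cation in a Prins reaction, and the tertiary allylic C5–H is not acidified enough to racemise. NaBH4 in MeOH added at −78 °C reduces only the aldehyde, which stops both Lewis acid reopening (drift of C2 to the 2,3-trans isomer) and epimerisation at C3, while the 3,4-trans arrangement keeps the new alkoxide from adding to the enoate (a trans-fused bicyclic ether would result).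

Step 5
Reactants: 8 ethyl (2E)-3-[(3R,4R,5R)-4-(hydroxymethyl)-5-(3,4,5-trimethoxyphenyl)oxolan-3-yl]-3-(3,4,5-trimethoxyphenyl)prop-2-enoate
Product: 9 ethyl 2,3-dihydroxy-3-[(3S,4R,5R)-4-(hydroxymethyl)-5-(3,4,5-trimethoxyphenyl)oxolan-3-yl]-3-(3,4,5-trimethoxyphenyl)propanoate (syn diol, both facial diastereomers)
Conditions: K2OsO2(OH)4 (2 mol%), NMO, citric acid, tBuOH/H2O (1:1), rt
Reagents that add atoms: N-methylmorpholine N-oxide, C[N+]1([O-])CCOCC1; water, O
Why: Upjohn-type OsO4-catalysed syn-dihydroxylation with NMO as terminal oxidant, run with citric acid to speed osmate ester hydrolysis on the electron-poor alkene; the two new carbinol centres are destroyed in step 6, so facial selectivity does not matter, and the primary alcohol, aryl ethers and benzylic ring ether are inert.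

Step 6
Reactants: 9 ethyl 2,3-dihydroxy-3-[(3S,4R,5R)-4-(hydroxymethyl)-5-(3,4,5-trimethoxyphenyl)oxolan-3-yl]-3-(3,4,5-trimethoxyphenyl)propanoate
Product: 10 [(3S,4R,5R)-4-(hydroxymethyl)-5-(3,4,5-trimethoxyphenyl)oxolan-3-yl](3,4,5-trimethoxyphenyl)methanone, the target (2R,3R,4S in the locants above)
Conditions: NaIO4, THF/H2O, 0 °C to rt
Reagents that add atoms: none
Why: Malaprade periodate cleavage of the vicinal diol releases the aryl ketone and ethyl glyoxylate under near-neutral conditions, so C4, now α to the ketone and β to the ring oxygen, should neither epimerise (it already has the favoured trans relation to C3) nor open by retro-oxa-Michael elimination, and the hydroxymethyl group cannot close a hemiketal because that ring would be trans-fused.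

Compound list
1 | (Z)-but-2-ene-1,4-diol | OC/C=C\CO | starting material
2 | 3,4,5-trimethoxybenzaldehyde | COc1cc(C=O)cc(OC)c1OC | starting material
3 | 2-(3,4,5-trimethoxyphenyl)-4,7-dihydro-1,3-dioxepine | COc1cc(C2OCC=CCO2)cc(OC)c1OC | intermediate
4 | ethyl 3-oxo-3-(3,4,5-trimethoxyphenyl)propanoate | CCOC(=O)CC(=O)c1cc(OC)c(OC)c(OC)c1 | starting material
5 | ethyl (2Z)-3-(3,4,5-trimethoxyphenyl)-3-{[(trifluoromethyl)sulfonyl]oxy}prop-2-enoate | CCOC(=O)/C=C(\OS(=O)(=O)C(F)(F)F)c1cc(OC)c(OC)c(OC)c1 | intermediate
6 | ethyl (2E)-3-[(5R)-2-(3,4,5-trimethoxyphenyl)-4,5-dihydro-1,3-dioxepin-5-yl]-3-(3,4,5-trimethoxyphenyl)prop-2-enoate, both C2 epimers | COc1cc(/C(=C/C(=O)OCC)[C@@H]2COC(c3cc(OC)c(OC)c(OC)c3)OC=C2)cc(OC)c1OC | intermediate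
7 | ethyl (2E)-3-[(3R,4S,5R)-4-formyl-5-(3,4,5-trimethoxyphenyl)oxolan-3-yl]-3-(3,4,5-trimethoxyphenyl)prop-2-enoate, formed and reduced in the flask | COc1cc(/C(=C/C(=O)OCC)[C@@H]2CO[C@@H](c3cc(OC)c(OC)c(OC)c3)[C@H]2C=O)cc(OC)c1OC | intermediate
8 | ethyl (2E)-3-[(3R,4R,5R)-4-(hydroxymethyl)-5-(3,4,5-trimethoxyphenyl)oxolan-3-yl]-3-(3,4,5-trimethoxyphenyl)prop-2-enoate | COc1cc(/C(=C/C(=O)OCC)[C@@H]2CO[C@@H](c3cc(OC)c(OC)c(OC)c3)[C@H]2CO)cc(OC)c1OC | intermediate
9 | ethyl 2,3-dihydroxy-3-[(3S,4R,5R)-4-(hydroxymethyl)-5-(3,4,5-trimethoxyphenyl)oxolan-3-yl]-3-(3,4,5-trimethoxyphenyl)propanoate, syn diol, both facial diastereomers | COc1cc(C(O)(C(O)C(=O)OCC)[C@@H]2CO[C@@H](c3cc(OC)c(OC)c(OC)c3)[C@H]2CO)cc(OC)c1OC | intermediate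
10 | [(3S,4R,5R)-4-(hydroxymethyl)-5-(3,4,5-trimethoxyphenyl)oxolan-3-yl](3,4,5-trimethoxyphenyl)methanone | COc1cc(C(=O)[C@@H]2CO[C@@H](c3cc(OC)c(OC)c(OC)c3)[C@H]2CO)cc(OC)c1OC | target

Total step count: 6. Longest linear sequence: 5 steps (steps 1, 3, 4, 5, 6 from 1 and 2; equally steps 2, 3, 4, 5, 6 from 4).

Steps most likely to fail

Step 3 (Heck alkenylation). The catalyst may discriminate poorly between the two enantiotopic alkene carbons, and insertion may be slow, because the cis ester can chelate the cationic alkenylpalladium intermediate and occupy the site the alkene needs. The fallback replaces induction by resolution. Setting out from 3 and 5, the coupling is run with an achiral catalyst (Pd(OAc)2, 1,3-bis(diphenylphosphino)propane, iPr2NEt, DMF, 80 °C) to give the racemic vinyl acetal F1. The contraction and in situ reduction of step 4 convert it into the racemic 2,3-cis-3,4-trans alcohol F2. Esterification with (R)-2-methoxy-2-phenylacetic acid (DCC, DMAP, CH2Cl2) gives the (R)-O-methylmandelate of the (3R,4R,5R)-alcohol F3 and the diastereomeric ester of the (3S,4S,5S)-alcohol F4, which are separated by chromatography or crystallisation. Ethanolysis of F3 (K2CO3, EtOH, rt, which leaves the ethyl enoate unchanged) returns to the route at 8.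

Step 4 (ring contraction). The kinetic 2,3-cis preference may erode, either by reopening of the new C2–C3 bond under the Lewis acid before hydride arrives, or by incomplete convergence of the two acetal epimers if the ion pair collapses faster than it reorganises.

Step 5 (dihydroxylation). Osmylation of the hindered, ester-deactivated trisubstituted alkene may be so slow that the catalyst dies or over-oxidation sets in. The fallback makes the alkene electron-rich before it is cleaved. Setting out from 8, iBu2AlH (CH2Cl2, −78 °C) reduces the ester to the allylic alcohol F5. OsO4 (cat.)/NMO should then dihydroxylate the styrene-type alkene readily to the tetraol F6. NaIO4 (2 equiv, THF/H2O) cleaves both glycol bonds with loss of formic acid and formaldehyde and returns to the route at the target 10.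

Further compounds
F1 | step 3 | racemic ethyl (2E)-3-[2-(3,4,5-trimethoxyphenyl)-4,5-dihydro-1,3-dioxepin-5-yl]-3-(3,4,5-trimethoxyphenyl)prop-2-enoate | COc1cc(/C(=C/C(=O)OCC)C2COC(c3cc(OC)c(OC)c(OC)c3)OC=C2)cc(OC)c1OC
F2 | step 3 | racemic ethyl (2E)-3-[(3R*,4R*,5R*)-4-(hydroxymethyl)-5-(3,4,5-trimethoxyphenyl)oxolan-3-yl]-3-(3,4,5-trimethoxyphenyl)prop-2-enoate (both enantiomers) | COc1cc(/C(=C/C(=O)OCC)[C@@H]2CO[C@@H](c3cc(OC)c(OC)c(OC)c3)[C@H]2CO)cc(OC)c1OC.COc1cc(/C(=C/C(=O)OCC)[C@H]2CO[C@H](c3cc(OC)c(OC)c(OC)c3)[C@@H]2CO)cc(OC)c1OC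
F3 | step 3 | ethyl (2E)-3-[(3R,4R,5R)-4-({[(2R)-2-methoxy-2-phenylacetyl]oxy}methyl)-5-(3,4,5-trimethoxyphenyl)oxolan-3-yl]-3-(3,4,5-trimethoxyphenyl)prop-2-enoate | COc1cc(/C(=C/C(=O)OCC)[C@@H]2CO[C@@H](c3cc(OC)c(OC)c(OC)c3)[C@H]2COC(=O)[C@H](OC)c4ccccc4)cc(OC)c1OC
F4 | step 3 | ethyl (2E)-3-[(3S,4S,5S)-4-({[(2R)-2-methoxy-2-phenylacetyl]oxy}methyl)-5-(3,4,5-trimethoxyphenyl)oxolan-3-yl]-3-(3,4,5-trimethoxyphenyl)prop-2-enoate (separated off) | COc1cc(/C(=C/C(=O)OCC)[C@H]2CO[C@H](c3cc(OC)c(OC)c(OC)c3)[C@@H]2COC(=O)[C@H](OC)c4ccccc4)cc(OC)c1OC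
F5 | step 5 | (2E)-3-[(3R,4R,5R)-4-(hydroxymethyl)-5-(3,4,5-trimethoxyphenyl)oxolan-3-yl]-3-(3,4,5-trimethoxyphenyl)prop-2-en-1-ol | COc1cc(/C(=C/CO)[C@@H]2CO[C@@H](c3cc(OC)c(OC)c(OC)c3)[C@H]2CO)cc(OC)c1OC
F6 | step 5 | 3-[(3S,4R,5R)-4-(hydroxymethyl)-5-(3,4,5-trimethoxyphenyl)oxolan-3-yl]-3-(3,4,5-trimethoxyphenyl)propane-1,2,3-triol (syn diol, both facial diastereomers) | COc1cc(C(O)(C(O)CO)[C@@H]2CO[C@@H](c3cc(OC)c(OC)c(OC)c3)[C@H]2CO)cc(OC)c1OC
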